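**Retrosynthetic overview**
- The target is a cis-fused bis(pyranoquinolinone). The usual disconnection is the [4+2] dimerisation of N-methylflindersine (quinone methide plus pyran alkene); here the roles of the two halves are inverted.
- Ring B is cut first: an acid-catalysed cationic [4+2] (oxa-Povarov type) between an enantioenriched 4H-pyrano[3,2-c]quinolinone (cis enol ether, 2π partner) and the aryloxycarbenium ion from a 4-isopropenyloxyquinolinone.
- The 4H-pyran comes from dehydration of a lactol, itself made by iminium-catalysed Michael addition/hemiacetalisation of 4-hydroxy-1-methylquinolin-2-one with (2E)-5-methylhexa-2,4-dienal. This sets the isobutenyl-bearing centre.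
- The isopropenyl ether comes from copper-catalysed O-alkenylation of the same quinolinone; the dienal from Wittig homologation of prenal.
- Ring order: quinolinone (bought), then pyran ring A, then pyran ring B; the two remaining stereocentres are relayed from the first.

Assumption: the facial sense of the prolinol catalyst in step 2 follows the usual steric-shielding model ((R)-catalyst gives (R)-adduct); if the measured configuration is opposite, the (S)-catalyst is used.

**Step 1**
Reactants: 1 3-methylbut-2-enal (prenal); 2 (triphenylphosphoranylidene)acetaldehyde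
Product: 3 (2E)-5-methylhexa-2,4-dienal
Conditions: 1 (3 equiv), toluene, 80 °C, 16 h
Reagents that add atoms: none
Why: Wittig olefination with a stabilised formyl ylide gives the (E)-enal, and the excess of 1 limits a second homologation of the product.

**Step 2**
Reactants: 3 (2E)-5-methylhexa-2,4-dienal; 4 4-hydroxy-1-methylquinolin-2(1H)-one
Product: 6 (4R)-2-hydroxy-6-methyl-4-(2-methylprop-1-en-1-yl)-3,4-dihydro-2H-pyrano[3,2-c]quinolin-5(6H)-one (both anomers), via open-chain aldehyde 5 (not isolated)
Conditions: (R)-2-[diphenyl(trimethylsilyloxy)methyl]pyrrolidine (10 mol%), PhCO2H (10 mol%), CH2Cl2, 0 °C to rt, 24 h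
Reagents that add atoms: none
Why: Iminium-ion catalysed Michael addition of C3 of 4 to the β-carbon of 3 (the dimethyl-substituted δ-carbon is too hindered for 1,6-addition), in which the diphenyl(silyloxy)methyl group blocks one face of the E-iminium ion and sets the (R) centre of 5, followed by spontaneous hemiacetalisation of the 4-OH onto the aldehyde.

**Step 3**
Reactants: 6 the lactol from step 2
Product: 8 (4S)-6-methyl-4-(2-methylprop-1-en-1-yl)-4H-pyrano[3,2-c]quinolin-5(6H)-one, via anomeric mesylate 7 (not isolated)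
Conditions: MsCl (1.5 equiv), Et3N (4 equiv), CH2Cl2, 0 °C to rt
Reagents that add atoms: none
Why: Mesylation of the anomeric hydroxyl and base-induced elimination through the oxocarbenium ion (the standard lactol-to-glycal dehydration) gives the cyclic enol ether; C4 is untouched, and its descriptor changes from R to S only because the CIP priorities change.

**Step 4**
Reactants: 4 4-hydroxy-1-methylquinolin-2(1H)-one; 9 4,4,5,5-tetramethyl-2-(prop-1-en-2-yl)-1,3,2-dioxaborolane
Product: 10 1-methyl-4-(prop-1-en-2-yloxy)quinolin-2(1H)-one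
Conditions: Cu(OAc)2 (20 mol%), pyridine (2 equiv), 4 Å molecular sieves, O2 (1 atm), MeCN, 40 °C
Reagents that add atoms: none
Why: Chan–Lam–Evans oxidative C–O coupling, in which the acidic enol hydroxyl (a vinylogous carboxylic acid) is O-alkenylated by the alkenylboronate at copper just as carboxylic acids and phenols give enol esters and aryl vinyl ethers; no stereocentre is formed.

**Step 5**
Reactants: 8 the 4H-pyran from step 3; 10 the isopropenyl ether from step 4
Product: 13 CNP0210533.1 (the target), via aryloxycarbenium ion 11 (not isolated), via pyranylium ion 12 (not isolated)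
Conditions: Tf2NH (10 mol%), 4 Å molecular sieves, CH2Cl2, −78 °C; 10 (1.5 equiv) added over 4 h by syringe pump; then −40 °C, 2 h; Et3N quench at −40 °C
Reagents that add atoms: none
Why: Proposed new method: the acid protonates the isopropenyl ether 10 at its CH2 terminus to give the tertiary aryloxycarbenium ion 11 (a cationic 2-oxadiene), the cis enol ether of 8 attacks it through C3 from the face opposite the pseudo-axial isobutenyl group on C4 (setting the new C–CMe2 bond trans to the isobutenyl group), and the cyclic oxocarbenium ion 12 is then captured by C3 of the tethered 4-alkoxyquinolinone in a six-membered Friedel–Crafts closure on the tether face (cis ring fusion, setting the O–CH–aryl centre) before proton loss returns the acid; the closest known reaction type is the Povarov reaction of N-aryl iminium ions with cyclic enol ethers and its oxygen analogue (oxa-Povarov reaction of aryl oxocarbenium ions with alkenes), both of which give cis-fused adducts, and slow addition of 10 is used to suppress its self-condensation.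

**Compound list**
1 | 3-methylbut-2-enal (prenal) | CC(C)=CC=O | starting material
2 | (triphenylphosphoranylidene)acetaldehyde | O=CC=P(c1ccccc1)(c1ccccc1)c1ccccc1 | starting material
3 | (2E)-5-methylhexa-2,4-dienal | CC(C)=C/C=C/C=O | intermediate
4 | 4-hydroxy-1-methylquinolin-2(1H)-one | Cn1c(=O)cc(O)c2ccccc12 | starting material
5 | 4-hydroxy-1-methyl-3-[(3R)-5-methyl-1-oxohex-4-en-3-yl]quinolin-2(1H)-one | CC(C)=C[C@@H](CC=O)c1c(O)c2ccccc2n(C)c1=O | intermediate
6 | (4R)-2-hydroxy-6-methyl-4-(2-methylprop-1-en-1-yl)-3,4-dihydro-2H-pyrano[3,2-c]quinolin-5(6H)-one (both anomers) | CC(C)=C[C@@H]1c2c(c3ccccc3n(C)c2=O)OC(O)C1 | intermediate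
7 | (4R)-6-methyl-4-(2-methylprop-1-en-1-yl)-5-oxo-3,4,5,6-tetrahydro-2H-pyrano[3,2-c]quinolin-2-yl methanesulfonate | CC(C)=C[C@@H]1c2c(c3ccccc3n(C)c2=O)OC(OS(C)(=O)=O)C1 | intermediate
8 | (4S)-6-methyl-4-(2-methylprop-1-en-1-yl)-4H-pyrano[3,2-c]quinolin-5(6H)-one | CC(C)=C[C@@H]1c2c(c3ccccc3n(C)c2=O)OC=C1 | intermediate
9 | 4,4,5,5-tetramethyl-2-(prop-1-en-2-yl)-1,3,2-dioxaborolane | CC(=C)B1OC(C)(C)C(C)(C)O1 | starting material
10 | 1-methyl-4-(prop-1-en-2-yloxy)quinolin-2(1H)-one | CC(=C)Oc1cc(=O)n(C)c2ccccc12 | intermediate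
11 | (1-methyl-2-oxo-1,2-dihydroquinolin-4-yl)(propan-2-ylidene)oxonium | CC(C)=[O+]c1cc(=O)n(C)c2ccccc12 | intermediate
12 | (3R,4S)-6-methyl-3-{2-[(1-methyl-2-oxo-1,2-dihydroquinolin-4-yl)oxy]propan-2-yl}-4-(2-methylprop-1-en-1-yl)-5-oxo-3,4,5,6-tetrahydropyrano[3,2-c]quinolin-1-ium | CC(C)=C[C@@H]1c2c(c3ccccc3n(C)c2=O)[O+]=C[C@H]1C(C)(C)Oc1cc(=O)n(C)c2ccccc12 | intermediate
13 | CNP0210533.1: cis-fused bis(pyranoquinolinone); the carbon bearing the 2-methylprop-1-enyl group is S, the O–CH–quinolinyl carbon is R, the ring-fusion CH next to the CMe2–O group is S; the isobutenyl group is trans to the CMe2 group | CC(C)=C[C@@H]1c2c(c3ccccc3n(C)c2=O)O[C@H]2c3c(c4ccccc4n(C)c3=O)OC(C)(C)[C@@H]12 | target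

**Totals**
Total step count: 5. Longest linear sequence: 4 (steps 1, 2, 3, 5); step 4 is a one-step side branch.

**Steps most likely to fail and fallbacks**

Step 5 (key annulation). The carbenium ion 11 may self-condense with 10, abstract hydride from the doubly allylic C4–H of 8, or transfer the quinolinyl group instead of adding at carbon. The fallback builds the same tether stepwise and sets out from 8. TiCl4-mediated addition of the enol ether to acetone (CH2Cl2, −78 °C, MeOH/Et3N quench), anti to the isobutenyl group, gives (3R,4S)-3-(2-hydroxypropan-2-yl)-2-methoxy-6-methyl-4-(2-methylprop-1-en-1-yl)-3,4-dihydro-2H-pyrano[3,2-c]quinolin-5(6H)-one F1. Cl3CCN with catalytic 1,8-diazabicyclo[5.4.0]undec-7-ene converts the tertiary alcohol into 2-[(3R,4S)-2-methoxy-6-methyl-4-(2-methylprop-1-en-1-yl)-5-oxo-3,4,5,6-tetrahydro-2H-pyrano[3,2-c]quinolin-3-yl]propan-2-yl 2,2,2-trichloroacetimidate F2. This imidate alkylates the acidic 4-OH of 4 (BF3·OEt2, 5 mol%, cyclohexane/CH2Cl2, 0 °C) to give (3R,4S)-2-methoxy-6-methyl-3-{2-[(1-methyl-2-oxo-1,2-dihydroquinolin-4-yl)oxy]propan-2-yl}-4-(2-methylprop-1-en-1-yl)-3,4-dihydro-2H-pyrano[3,2-c]quinolin-5(6H)-one F3. Me3SiOTf at −78 °C ionises the anomeric methoxy group of F3, which rejoins the route at pyranylium ion 12 and closes to 13.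

Step 4 (O-alkenylation). The vinylogous acid may couple poorly with the pinacol boronate or be alkenylated at C3. The fallback sets out from 4 and forms the C–O bond by acylation and the C=C bond by carbonyl olefination. Ac2O/pyridine gives 1-methyl-2-oxo-1,2-dihydroquinolin-4-yl acetate F4, and methylenation of the ester carbonyl with (C5H5)2Ti(CH3)2 (toluene, 65 °C; the pyridone carbonyl is far less reactive) returns to 10.

Step 2 (enantioselective Michael addition). The quinolinone may give low ee or some 1,6-addition under iminium catalysis. The fallback sets out from 3 and 4 and uses acyl azolium catalysis instead. The reagents are the enantiomer of the aminoindanol-derived precatalyst (5aS,10bR)-2-(2,4,6-trimethylphenyl)-5a,10b-dihydro-4H,6H-indeno[2,1-b][1,2,4]triazolo[4,3-d][1,4]oxazin-2-ium tetrafluoroborate that delivers the (4R) product, i-Pr2NEt and 3,3′,5,5′-tetra-tert-butyldiphenoquinone in toluene. Michael addition/lactonisation of the α,β-unsaturated acyl azolium gives (4R)-6-methyl-4-(2-methylprop-1-en-1-yl)-3,4-dihydro-2H-pyrano[3,2-c]quinoline-2,5(6H)-dione F5. Reduction with i-Bu2AlH (CH2Cl2, −78 °C) returns to lactol 6.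

**Further compounds**
F1 | step 5 | (3R,4S)-3-(2-hydroxypropan-2-yl)-2-methoxy-6-methyl-4-(2-methylprop-1-en-1-yl)-3,4-dihydro-2H-pyrano[3,2-c]quinolin-5(6H)-one | CC(C)=C[C@@H]1c2c(c3ccccc3n(C)c2=O)OC(OC)[C@H]1C(C)(C)O
F2 | step 5 | 2-[(3R,4S)-2-methoxy-6-methyl-4-(2-methylprop-1-en-1-yl)-5-oxo-3,4,5,6-tetrahydro-2H-pyrano[3,2-c]quinolin-3-yl]propan-2-yl 2,2,2-trichloroacetimidate | CC(C)=C[C@@H]1c2c(c3ccccc3n(C)c2=O)OC(OC)[C@H]1C(C)(C)OC(=N)C(Cl)(Cl)Cl
F3 | step 5 | (3R,4S)-2-methoxy-6-methyl-3-{2-[(1-methyl-2-oxo-1,2-dihydroquinolin-4-yl)oxy]propan-2-yl}-4-(2-methylprop-1-en-1-yl)-3,4-dihydro-2H-pyrano[3,2-c]quinolin-5(6H)-one | CC(C)=C[C@@H]1c2c(c3ccccc3n(C)c2=O)OC(OC)[C@H]1C(C)(C)Oc1cc(=O)n(C)c2ccccc12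
F4 | step 4 | 1-methyl-2-oxo-1,2-dihydroquinolin-4-yl acetate | CC(=O)Oc1cc(=O)n(C)c2ccccc12
F5 | step 2 | (4R)-6-methyl-4-(2-methylprop-1-en-1-yl)-3,4-dihydro-2H-pyrano[3,2-c]quinoline-2,5(6H)-dione | CC(C)=C[C@@H]1c2c(c3ccccc3n(C)c2=O)OC(=O)C1
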